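A charge of 0.2 mol% of G carries this flask, and 1.10 equiv of D makes X the limiting reagent by the charges.

- delta: X 1.5 M; D 1.1 equiv; G 0.2 mol%; the very flask that is asked about, followed so far
- flask: X 1.5 M; D 1.10 equiv; G 0.2 mol%; time 20 min

delta run (percent of the X charged)

| time / min | L / % | X / % |
|---|---|---|
| 1.33 | 43.1 | 55.5 |
| 4.00 | 56.8 | 44.7 |
| 8.00 | 60.0 | 37.2 |
| 12.0 | 63.5 | 35.0 |
| 15.0 | 66.8 | 33.5 |

(scatter of a reading: 1 percentage point)

- north: at 20 min take out 90% of the L then present, then wait 6.0 min
- north-west: at 20 min add G, 50.0% of the amount charged, then wait 6.0 min
- south-east: change nothing and wait 6.0 min more

- L that was removed still counts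
- additions bring no volume worth counting

- L, in percent of the X first charged, at 20 min
- the remedy with the largest gain of L, or "none" below 2 percentage points (north / north-west / south-east / none)
- L present, with what was taken out counted in, in percent of the X first charged, after north
- L present, with what was taken out counted in, in percent of the X first charged, after south-east

Take the share of the charged D that has become L, which is L in percent of the X charged divided by the equivalents of D: the reading at 15.0 min puts it at 60.7%. For the opposite outcome, X used up, that share would have to reach 90.9%, which is more than the reading. The pace gives little hope of closing that distance. L rose 14 percentage points in 2.67 min early on, but 6.8 points in 7.00 min later, while X fell 3.7 points over those same minutes. Plain waiting counts as a remedy if L gains 2 points in 6.0 min.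

This reckoning of my own lets the pace go on falling, so the share stays near its reading. L at 20 min then lies close to 66.8%, and waiting adds less than the margin. With 33.5% of X still present at the last reading, a falling pace points to a loss of G or of D; the readings do not tell which, but G is the one of the two that the options add, so this reckoning chooses adding G.

The forecast gave 70.5% (69% to 72%), which is higher than this reckoning, with 74.5% after north and 74% after south-east. It chose north-west: “Fresh G should give a small second burst”.

The flask gives 67.0% at 20 min, and north-west is best, gaining 5.2 points against 0.99 points for north and 0.67 points for south-east, so L reaches 68.0% after north and 67.7% after south-east.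

    X + D + G → L + G, rate k1*[X]*[D]*[G]/(1 + ([X]/sat1)) (27.0 mM, k = 150 L² mol⁻² s⁻¹)
    D ⇌ E (K = 8.00, k = 0.0140 s⁻¹)
    G + L → Z (k = 0.00270 L mol⁻¹ s⁻¹)

At 20.0 min, 4.14% of the charged D stands free and E holds 0.573 M. Left alone until 200 min, the flask reaches 68.1%, a share of 61.9%, still less than 90.9%.

In the neighbour charged with 0.440 equiv of D, the carried share gives L of 26.7%. The computed flask gives 30.6%, a share of 69.5%.

The numbers in the tables were generated by integration for an exercise; noise was put on by code.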